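## Retrosynthetic overview

- Last C–C bond: the C3–CH2Ar bond of the lactone, by trans-selective enolate alkylation of a (4R)-4-(arylmethyl)butanolide (rings C/D half) with the benzylic bromide of the rings A/B half, followed by one global desilylation.
- Lactone ring: O1–C5 and C3–C4 are made together by annulating dichloroketene onto an (R at S, Z)-1-alkenyl p-tolyl sulfoxide (sulfonium [3,3] shift, then Pummerer-type lactonisation); chlorine and sulfur are then removed with Bu3SnH.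
- Enabling feature: in the γ-lactone, C5 is an unsubstituted O–CH2 bonded directly to the stereocentre C4 (H, CH2Ar). The C5–C4 pair can therefore be a former vinyl group carrying a removable sulfinyl group on C5, whose sulfur chirality is transferred to C4, while C3 (the ketene carbon) stays free for the later benzylation.
- Both 8–5′ units come from one N-arylacetyl oxazolidinone and silylated vanillin: boron syn-aldol then acid closure gives the trans-2,3-dihydrobenzofuran (first ring formed); magnesium anti-aldol gives the open (1S,2S)-1,3-diol. The lactone is the second and last ring formed.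

Key step: step 15

Abbreviations: TBS = tert-butyldimethylsilyl; ArE = 2-(TBS-oxy)-3-methoxy-5-(methoxycarbonyl)phenyl; ArG = 4-(TBS-oxy)-3-methoxyphenyl; Bf = (2S,3R)-2-ArG-3-(TBS-oxymethyl)-7-methoxy-2,3-dihydro-1-benzofuran-5-yl; Tol = 4-methylphenyl.

Assumption: the facial sense of the sulfur-controlled annulation and of the magnesium anti-aldol is taken from the chair (pseudo-equatorial p-tolyl) and chelated Z-enolate models of the parent reactions, and the bromovanillate ester, silylated vanillin, both 4-benzyloxazolidinones and both menthyl p-toluenesulfinates are taken as commercial.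

## Route

Step 1
Reactants: 1 methyl 3-bromo-4-hydroxy-5-methoxybenzoate
Product: 2 methyl 3-bromo-4-(TBS-oxy)-5-methoxybenzoate
Conditions: TBSCl, imidazole, DMF, 40 °C
Reagents that add atoms: tert-butyldimethylsilyl chloride, CC(C)(C)[Si](C)(C)Cl
Why: Imidazole-mediated O-silylation masks the only acidic OH before the organometallic steps and creates no stereocentre.

Step 2
Reactants: 2 methyl 3-bromo-4-(TBS-oxy)-5-methoxybenzoate
Product: 3 methyl 3-(2-tert-butoxy-2-oxoethyl)-4-(TBS-oxy)-5-methoxybenzoate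
Conditions: BrZnCH2CO2t-Bu, Pd2(dba)3 (2 mol %), XPhos (5 mol %), THF, 60 °C
Reagents that add atoms: (2-tert-butoxy-2-oxoethyl)zinc bromide, CC(C)(C)OC(=O)C[Zn]Br
Why: Palladium-catalysed α-arylation of a Reformatsky zinc enolate (Negishi-type coupling) replaces Br by the acetate arm and tolerates the methyl ester and the aryl silyl ether.

Step 3
Reactants: 3 methyl 3-(2-tert-butoxy-2-oxoethyl)-4-(TBS-oxy)-5-methoxybenzoate
Product: 4 (ArE)acetic acid
Conditions: TFA, CH2Cl2, 0 °C to rt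
Reagents that add atoms: none
Why: Acidolysis of the tert-butyl ester (E1 loss of isobutene) should leave the methyl ester and the hindered aryl silyl ether untouched.

Step 4
Reactants: 4 (ArE)acetic acid; 5 (S)-4-benzyl-1,3-oxazolidin-2-one
Product: 7 (4S)-4-benzyl-3-[(ArE)acetyl]-1,3-oxazolidin-2-one, via mixed pivalic anhydride 6 (not isolated)
Conditions: PivCl, Et3N, THF, −20 °C; then 5, LiCl, rt
Reagents that add atoms: pivaloyl chloride, CC(C)(C)C(Cl)=O (its acyl group is carried by 6 only)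
Why: N-Acylation of the Evans auxiliary through a mixed anhydride gives the imide used for both halves, the stereocentre being that of the auxiliary.

Step 5
Reactants: 7 (4S)-4-benzyl-3-[(ArE)acetyl]-1,3-oxazolidin-2-one; 8 4-(TBS-oxy)-3-methoxybenzaldehyde
Product: 9 (4S)-4-benzyl-3-[(2S,3S)-2-ArE-3-ArG-3-hydroxypropanoyl]-1,3-oxazolidin-2-one
Conditions: n-Bu2BOTf, i-Pr2NEt, CH2Cl2, −78 to 0 °C; then 8, −78 to 0 °C; pH 7 buffer, MeOH, H2O2
Reagents that add atoms: none
Why: Evans syn-aldol reaction, in which the Z boron enolate reacts through a closed chair with the auxiliary dipole opposed and should set (2S,3S), the α-centre being the future C3 of the benzofuran.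

Step 6
Reactants: 9 syn-aldol imide
Product: 10 (1S,2R)-1-ArG-2-ArE-propane-1,3-diol
Conditions: LiBH4, MeOH (1 equiv), THF, 0 °C
Reagents that add atoms: none
Why: Reductive cleavage of the N-acyl oxazolidinone by hydride attack at the exocyclic carbonyl gives the 1,3-diol without touching the stereocentres, and the deactivated aryl methyl ester should be much slower at 0 °C.

Step 7
Reactants: 10 (1S,2R)-1-ArG-2-ArE-propane-1,3-diol
Product: 11 methyl 3-[(1S,2R)-1,3-dihydroxy-1-(4-hydroxy-3-methoxyphenyl)propan-2-yl]-4-hydroxy-5-methoxybenzoate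
Conditions: TBAF, AcOH, THF, 0 °C
Reagents that add atoms: none
Why: Buffered fluoride cleavage of both aryl silyl ethers frees the ortho-phenol nucleophile and the para-phenol that activates the benzylic carbinol.

Step 8
Reactants: 11 bisphenol triol
Product: 12 methyl (2S,3R)-2-(4-hydroxy-3-methoxyphenyl)-3-(hydroxymethyl)-7-methoxy-2,3-dihydro-1-benzofuran-5-carboxylate
Conditions: CSA (10 mol %), MeCN, rt
Reagents that add atoms: none
Why: Acid-catalysed dehydrative cyclisation through the p-hydroxybenzyl cation (quinone methide) with 5-exo attack of the ortho-phenol gives the favoured 2,3-trans ring, so C2 is set (S) by the existing C3 centre whatever the carbinol configuration.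

Step 9
Reactants: 12 dihydrobenzofuran diol ester
Product: 13 methyl (2S,3R)-2-ArG-3-(TBS-oxymethyl)-7-methoxy-2,3-dihydro-1-benzofuran-5-carboxylate (Bf–CO2Me)
Conditions: TBSCl, imidazole, DMF, rt
Reagents that add atoms: tert-butyldimethylsilyl chloride, CC(C)(C)[Si](C)(C)Cl
Why: Silyl ether formation on the phenol and the primary alcohol gives the protecting-group pattern that is removed by fluoride at the end.

Step 10
Reactants: 13 Bf–CO2Me
Product: 14 Bf–CH2OH
Conditions: DIBAL-H, CH2Cl2, −78 °C; Rochelle salt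
Reagents that add atoms: none
Why: Hydride reduction of the ester to the benzylic alcohol is compatible with aryl and alkyl silyl ethers.

Step 11
Reactants: 14 Bf–CH2OH
Product: 15 Bf–CH2Br
Conditions: CBr4, PPh3, CH2Cl2, 0 °C
Reagents that add atoms: carbon tetrabromide, BrC(Br)(Br)Br
Why: Appel bromination converts the primary benzylic alcohol into the bromide under neutral conditions.

Step 12
Reactants: 15 Bf–CH2Br
Product: 16 5-(prop-2-yn-1-yl) compound Bf–CH2–C≡CH
Conditions: HC≡CMgBr (3 equiv), CuBr·SMe2 (10 mol %), THF, 0 °C to rt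
Reagents that add atoms: ethynylmagnesium bromide, C#C[Mg]Br
Why: Copper-catalysed substitution of a benzylic bromide by an alkynyl Grignard reagent gives the 3-arylpropyne.

Step 13
Reactants: 16 Bf–CH2–C≡CH; 17 (1R,2S,5R)-menthyl (S)-4-methylbenzenesulfinate
Product: 18 (S at sulfur) alkynyl sulfoxide Bf–CH2–C≡C–S(O)Tol
Conditions: EtMgBr, THF, 0 °C to rt; then 17, toluene, −20 °C
Reagents that add atoms: none
Why: Andersen sulfinate substitution, in which the magnesium acetylide displaces menthoxide at sulfur with inversion, fixes the sulfur stereocentre.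

Step 14
Reactants: 18 alkynyl sulfoxide
Product: 19 (R at sulfur, Z) alkenyl sulfoxide Bf–CH2–CH=CH–S(O)Tol
Conditions: H2 (1 atm), RhCl(PPh3)3 (5 mol %), benzene, rt
Reagents that add atoms: none
Why: Sulfinyl-directed syn-semihydrogenation with Wilkinson's catalyst should give the Z-alkenyl sulfoxide without change at sulfur.

Step 15
Reactants: 19 (R at sulfur, Z) alkenyl sulfoxide
Product: 22 (4S,5R)-3,3-dichloro-4-(Bf-methyl)-5-(Tol-sulfanyl)oxolan-2-one, via acyloxysulfonium enolate 20 (not isolated), via thionium carboxylate 21 (not isolated)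
Conditions: Cl3CCOCl (3 equiv), Zn–Cu couple, THF, −45 to 0 °C
Reagents that add atoms: trichloroacetyl chloride, ClC(Cl)(Cl)C(Cl)=O (delivers dichloroketene, ClC(Cl)=C=O)
Why: The sulfinyl oxygen of 19 adds to the carbonyl carbon of dichloroketene to give acyloxysulfonium enolate 20, which undergoes a charge-accelerated [3,3]-sigmatropic shift (new C3–C4 bond, S–O cleavage) to thionium carboxylate 21, whose carboxylate then adds to the thionium carbon (new O1–C5 bond). The closest known reaction is the Marino lactonisation of enantiopure 1-alkenyl p-tolyl sulfoxides with dichloroketene. The lactone ring is closed by 5-exo-trig attack of the carboxylate oxygen on the C=S+ carbon, after the C–C bond has been made through a six-membered chair array. C4 is controlled by the sulfur stereocentre together with the Z geometry: p-tolyl sits pseudo-equatorial in the chair (an axial tolyl would suffer 1,3-allylic strain with the Z substituent), so the enolate carbon is delivered to the face that gives the arrangement which becomes (4R) in the dechlorinated lactone; the temporary C5 centre should form cis to the C4 substituent and is removed in step 16. The step needs O-attack and rearrangement to outrun [2+2] cycloaddition and γ-deprotonation (vinylogous Pummerer), which the electrophilic ketene, the absence of base and the low temperature should secure; all hydroxyl groups are silylated, so the acid chloride finds no other nucleophile.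

Step 16
Reactants: 22 dichloro(arylthio)lactone
Product: 23 (4R)-4-(Bf-methyl)oxolan-2-one
Conditions: n-Bu3SnH (5 equiv), AIBN (cat.), toluene, 100 °C
Reagents that add atoms: none
Why: Radical chain reduction, in which stannyl radicals abstract both α-chlorines and cleave the C5–S bond of the O,S-acetal, leaves C4 untouched.

Step 17
Reactants: 7 (4S)-4-benzyl-3-[(ArE)acetyl]-1,3-oxazolidin-2-one; 8 4-(TBS-oxy)-3-methoxybenzaldehyde
Product: 25 (4S)-4-benzyl-3-[(2R,3S)-2-ArE-3-ArG-3-hydroxypropanoyl]-1,3-oxazolidin-2-one, via trimethylsilyl ether 24 (not isolated)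
Conditions: MgCl2 (20 mol %), Et3N, TMSCl, EtOAc, rt; then MeOH, PPTS (cat.), 0 °C
Reagents that add atoms: chlorotrimethylsilane, C[Si](C)(C)Cl (its silyl group is carried by 24 only)
Why: Magnesium halide-catalysed direct anti-aldol reaction of the Evans imide (soft enolisation, silyl trapping), in which the chelated Z enolate is attacked on the face away from the auxiliary benzyl group through a boat-like transition state, should set (2R,3S).

Step 18
Reactants: 25 anti-aldol imide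
Product: 26 (1S,2S)-1-ArG-2-ArE-propane-1,3-diol
Conditions: LiBH4, MeOH (1 equiv), THF, 0 °C
Reagents that add atoms: none
Why: Reductive cleavage of the imide as in step 6 gives the open 1,3-diol unit with both stereocentres intact.

Step 19
Reactants: 26 (1S,2S)-diol
Product: 27 methyl 3-[(1S,2S)-1,3-bis(TBS-oxy)-1-ArG-propan-2-yl]-4-(TBS-oxy)-5-methoxybenzoate
Conditions: TBSOTf, 2,6-lutidine, CH2Cl2, −78 to 0 °C
Reagents that add atoms: tert-butyldimethylsilyl triflate, CC(C)(C)[Si](C)(C)OS(=O)(=O)C(F)(F)F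
Why: Silylation of both hydroxyls under buffered conditions blocks ionisation of the benzylic carbinol in the later steps.

Step 20
Reactants: 27 tetrasilyl ester
Product: 28 corresponding benzylic alcohol (CO2Me replaced by CH2OH)
Conditions: DIBAL-H, CH2Cl2, −78 °C; Rochelle salt
Reagents that add atoms: none
Why: Hydride reduction of the ester gives the benzylic alcohol without affecting the silyl ethers.

Step 21
Reactants: 28 benzylic alcohol
Product: 29 corresponding benzylic bromide (CH2Br)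
Conditions: CBr4, PPh3, CH2Cl2, 0 °C
Reagents that add atoms: carbon tetrabromide, BrC(Br)(Br)Br
Why: Appel bromination gives the electrophile for the lactone alkylation under non-acidic conditions.

Step 22
Reactants: 23 (4R)-4-(Bf-methyl)oxolan-2-one; 29 benzylic bromide
Product: 30 hexa-TBS ether of the target with the (3R,4R)-trans-3,4-disubstituted lactone
Conditions: LiHMDS, THF, −78 °C; then 29, DMPU, −78 to −30 °C
Reagents that add atoms: none
Why: Alkylation of the lactone lithium enolate should occur anti to the C4 substituent (1,2-induction, the standard entry to trans-dibenzylbutyrolactones), setting C3 as (R).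

Step 23
Reactants: 30 hexa-TBS ether
Product: 31 CNP0186558.2
Conditions: TBAF, AcOH (1:1), THF, 0 °C to rt
Reagents that add atoms: none
Why: Buffered fluoride desilylation removes all six silyl groups while avoiding phenoxide-driven quinone methide formation and the acid-catalysed closure of the open diol unit to a second benzofuran.

## Compound list

1 | methyl 3-bromo-4-hydroxy-5-methoxybenzoate | COC(=O)c1cc(Br)c(O)c(OC)c1 | starting material
2 | methyl 3-bromo-4-(TBS-oxy)-5-methoxybenzoate | COC(=O)c1cc(Br)c(O[Si](C)(C)C(C)(C)C)c(OC)c1 | intermediate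
3 | methyl 3-(2-tert-butoxy-2-oxoethyl)-4-(TBS-oxy)-5-methoxybenzoate | COC(=O)c1cc(CC(=O)OC(C)(C)C)c(O[Si](C)(C)C(C)(C)C)c(OC)c1 | intermediate
4 | [2-(TBS-oxy)-3-methoxy-5-(methoxycarbonyl)phenyl]acetic acid | COC(=O)c1cc(CC(=O)O)c(O[Si](C)(C)C(C)(C)C)c(OC)c1 | intermediate
5 | (S)-4-benzyl-1,3-oxazolidin-2-one | O=C1N[C@@H](Cc2ccccc2)CO1 | starting material
6 | mixed anhydride of 4 with pivalic acid | COC(=O)c1cc(CC(=O)OC(=O)C(C)(C)C)c(O[Si](C)(C)C(C)(C)C)c(OC)c1 | intermediate
7 | (4S)-4-benzyl-3-[(ArE)acetyl]-1,3-oxazolidin-2-one | COC(=O)c1cc(CC(=O)N2[C@@H](Cc3ccccc3)COC2=O)c(O[Si](C)(C)C(C)(C)C)c(OC)c1 | intermediate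
8 | 4-(TBS-oxy)-3-methoxybenzaldehyde | COc1cc(C=O)ccc1O[Si](C)(C)C(C)(C)C | starting material
9 | (4S)-4-benzyl-3-[(2S,3S)-2-ArE-3-ArG-3-hydroxypropanoyl]-1,3-oxazolidin-2-one | COc1cc([C@@H](O)[C@@H](C(=O)N2[C@@H](Cc3ccccc3)COC2=O)c2cc(C(=O)OC)cc(OC)c2O[Si](C)(C)C(C)(C)C)ccc1O[Si](C)(C)C(C)(C)C | intermediate
10 | (1S,2R)-1-ArG-2-ArE-propane-1,3-diol | COc1cc([C@@H](O)[C@@H](CO)c2cc(C(=O)OC)cc(OC)c2O[Si](C)(C)C(C)(C)C)ccc1O[Si](C)(C)C(C)(C)C | intermediate
11 | methyl 3-[(1S,2R)-1,3-dihydroxy-1-(4-hydroxy-3-methoxyphenyl)propan-2-yl]-4-hydroxy-5-methoxybenzoate | COc1cc([C@@H](O)[C@@H](CO)c2cc(C(=O)OC)cc(OC)c2O)ccc1O | intermediate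
12 | methyl (2S,3R)-2-(4-hydroxy-3-methoxyphenyl)-3-(hydroxymethyl)-7-methoxy-2,3-dihydro-1-benzofuran-5-carboxylate | COC(=O)c1cc(OC)c2c(c1)[C@H](CO)[C@@H](c1ccc(O)c(OC)c1)O2 | intermediate
13 | methyl (2S,3R)-2-ArG-3-(TBS-oxymethyl)-7-methoxy-2,3-dihydro-1-benzofuran-5-carboxylate | COC(=O)c1cc(OC)c2c(c1)[C@H](CO[Si](C)(C)C(C)(C)C)[C@@H](c1ccc(O[Si](C)(C)C(C)(C)C)c(OC)c1)O2 | intermediate
14 | [(2S,3R)-2-ArG-3-(TBS-oxymethyl)-7-methoxy-2,3-dihydro-1-benzofuran-5-yl]methanol | OCc1cc(OC)c2c(c1)[C@H](CO[Si](C)(C)C(C)(C)C)[C@@H](c1ccc(O[Si](C)(C)C(C)(C)C)c(OC)c1)O2 | intermediate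
15 | (2S,3R)-5-(bromomethyl)-2-ArG-3-(TBS-oxymethyl)-7-methoxy-2,3-dihydro-1-benzofuran | BrCc1cc(OC)c2c(c1)[C@H](CO[Si](C)(C)C(C)(C)C)[C@@H](c1ccc(O[Si](C)(C)C(C)(C)C)c(OC)c1)O2 | intermediate
16 | (2S,3R)-2-ArG-3-(TBS-oxymethyl)-7-methoxy-5-(prop-2-yn-1-yl)-2,3-dihydro-1-benzofuran | C#CCc1cc(OC)c2c(c1)[C@H](CO[Si](C)(C)C(C)(C)C)[C@@H](c1ccc(O[Si](C)(C)C(C)(C)C)c(OC)c1)O2 | intermediate
17 | (1R,2S,5R)-menthyl (S)-4-methylbenzenesulfinate | Cc1ccc(cc1)[S@@](=O)O[C@H]1[C@H](C(C)C)CC[C@@H](C)C1 | starting material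
18 | (S at sulfur) Bf–CH2–C≡C–S(O)Tol | Cc1ccc(cc1)[S@](=O)C#CCc1cc(OC)c2c(c1)[C@H](CO[Si](C)(C)C(C)(C)C)[C@@H](c1ccc(O[Si](C)(C)C(C)(C)C)c(OC)c1)O2 | intermediate
19 | (R at sulfur, Z) Bf–CH2–CH=CH–S(O)Tol | Cc1ccc(cc1)[S@](=O)/C=C\Cc1cc(OC)c2c(c1)[C@H](CO[Si](C)(C)C(C)(C)C)[C@@H](c1ccc(O[Si](C)(C)C(C)(C)C)c(OC)c1)O2 | intermediate
20 | S-[(2,2-dichloro-1-oxidoethenyl)oxy]sulfonium inner salt of 19 | Cc1ccc(cc1)[S@+](OC([O-])=C(Cl)Cl)/C=C\Cc1cc(OC)c2c(c1)[C@H](CO[Si](C)(C)C(C)(C)C)[C@@H](c1ccc(O[Si](C)(C)C(C)(C)C)c(OC)c1)O2 | intermediate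
21 | (3S)-2,2-dichloro-3-(Bf-methyl)-4-(Tol-sulfaniumylidene)butanoate (E thionium) | [O-]C(=O)C(Cl)(Cl)[C@@H](Cc1cc(OC)c2c(c1)[C@H](CO[Si](C)(C)C(C)(C)C)[C@@H](c1ccc(O[Si](C)(C)C(C)(C)C)c(OC)c1)O2)/C=[S+]/c1ccc(C)cc1 | intermediate
22 | (4S,5R)-3,3-dichloro-4-(Bf-methyl)-5-(Tol-sulfanyl)oxolan-2-one | ClC1(Cl)C(=O)O[C@H](Sc2ccc(C)cc2)[C@@H]1Cc1cc(OC)c2c(c1)[C@H](CO[Si](C)(C)C(C)(C)C)[C@@H](c1ccc(O[Si](C)(C)C(C)(C)C)c(OC)c1)O2 | intermediate
23 | (4R)-4-(Bf-methyl)oxolan-2-one | C1C(=O)OC[C@@H]1Cc1cc(OC)c2c(c1)[C@H](CO[Si](C)(C)C(C)(C)C)[C@@H](c1ccc(O[Si](C)(C)C(C)(C)C)c(OC)c1)O2 | intermediate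
24 | O-trimethylsilyl ether of 25 | COc1cc([C@@H](O[Si](C)(C)C)[C@H](C(=O)N2[C@@H](Cc3ccccc3)COC2=O)c2cc(C(=O)OC)cc(OC)c2O[Si](C)(C)C(C)(C)C)ccc1O[Si](C)(C)C(C)(C)C | intermediate
25 | (4S)-4-benzyl-3-[(2R,3S)-2-ArE-3-ArG-3-hydroxypropanoyl]-1,3-oxazolidin-2-one | COc1cc([C@@H](O)[C@H](C(=O)N2[C@@H](Cc3ccccc3)COC2=O)c2cc(C(=O)OC)cc(OC)c2O[Si](C)(C)C(C)(C)C)ccc1O[Si](C)(C)C(C)(C)C | intermediate
26 | (1S,2S)-1-ArG-2-ArE-propane-1,3-diol | COc1cc([C@@H](O)[C@H](CO)c2cc(C(=O)OC)cc(OC)c2O[Si](C)(C)C(C)(C)C)ccc1O[Si](C)(C)C(C)(C)C | intermediate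
27 | methyl 3-[(1S,2S)-1,3-bis(TBS-oxy)-1-ArG-propan-2-yl]-4-(TBS-oxy)-5-methoxybenzoate | COc1cc([C@@H](O[Si](C)(C)C(C)(C)C)[C@H](CO[Si](C)(C)C(C)(C)C)c2cc(C(=O)OC)cc(OC)c2O[Si](C)(C)C(C)(C)C)ccc1O[Si](C)(C)C(C)(C)C | intermediate
28 | benzylic alcohol from 27 (CH2OH in place of CO2Me) | COc1cc([C@@H](O[Si](C)(C)C(C)(C)C)[C@H](CO[Si](C)(C)C(C)(C)C)c2cc(CO)cc(OC)c2O[Si](C)(C)C(C)(C)C)ccc1O[Si](C)(C)C(C)(C)C | intermediate
29 | benzylic bromide from 28 (CH2Br) | COc1cc([C@@H](O[Si](C)(C)C(C)(C)C)[C@H](CO[Si](C)(C)C(C)(C)C)c2cc(CBr)cc(OC)c2O[Si](C)(C)C(C)(C)C)ccc1O[Si](C)(C)C(C)(C)C | intermediate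
30 | hexa-TBS ether of the target, (3R,4R)-lactone | COc1cc([C@@H](O[Si](C)(C)C(C)(C)C)[C@H](CO[Si](C)(C)C(C)(C)C)c2cc(C[C@H]3C(=O)OC[C@@H]3Cc3cc(OC)c4c(c3)[C@H](CO[Si](C)(C)C(C)(C)C)[C@@H](c3ccc(O[Si](C)(C)C(C)(C)C)c(OC)c3)O4)cc(OC)c2O[Si](C)(C)C(C)(C)C)ccc1O[Si](C)(C)C(C)(C)C | intermediate
31 | CNP0186558.2 | COc1cc([C@@H](O)[C@H](CO)c2cc(C[C@H]3C(=O)OC[C@@H]3Cc3cc(OC)c4c(c3)[C@H](CO)[C@@H](c3ccc(O)c(OC)c3)O4)cc(OC)c2O)ccc1O | target

## Step count and risks

Total steps: 23. Longest linear sequence: 18 steps (steps 1–16, then 22 and 23).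

Most likely to fail:

Step 15. Chirality transfer may be eroded by a competing chair with axial p-tolyl. The acyloxysulfonium salt may also be diverted by γ-deprotonation (vinylogous Pummerer) or by isomerisation to the allylic sulfoxide, and zinc chloride may cause desilylation. Fallback by auxiliary-controlled alkylation, setting out from bromide 15 and coming back at lactone 23: mono-tert-butyl succinate is attached to (R)-4-benzyl-1,3-oxazolidin-2-one (PivCl, Et3N, LiCl) to give succinyl imide F1. Its sodium enolate (NaHMDS, THF, −78 °C) is alkylated with 15 on the face away from the auxiliary benzyl group to give alkylated imide F2. LiBH4 removes the auxiliary to give hydroxy ester F3, which should close to 23 on warming with PPTS in toluene.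

Step 17. Conversion may be incomplete with the electron-rich aldehyde, the acidic α-aryl imide may undergo retro-aldol cleavage or α-epimerisation, and anti selectivity may be lower than with simple propionyl imides. Fallback by syn-aldol and inversion of the carbinol, setting out from acid 4 and coming back at 27: 4 is attached to (R)-4-benzyl-1,3-oxazolidin-2-one to give enantiomeric-auxiliary imide F4. The boron aldol with 8 (as in step 5) gives syn adduct F5, and LiBH4 gives syn diol F6. TBSCl and imidazole at 0 °C silylate only the primary hydroxyl to give mono-silyl ether F7, and Dess–Martin oxidation gives aryl ketone F8. Corey–Bakshi–Shibata reduction with the oxazaborolidine (single enantiomer, chosen for the (S) carbinol) and BH3·SMe2 should set that centre under reagent control to give anti alcohol F9; the Felkin preference opposes this, which is why it is only the fallback. TBSOTf and 2,6-lutidine then give 27.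

Step 13. The propargylic and benzylic CH2 may isomerise to the allene under the basic acetylide conditions, and a low Z selectivity in step 14 would feed the wrong lactone diastereomer. Fallback through the other alkene geometry and the enantiomeric sulfinate, setting out from alkyne 16 and coming back at 23: hydrozirconation with Cp2Zr(H)Cl followed by iodine gives (E)-alkenyl iodide F10. Iodine–lithium exchange (t-BuLi, Et2O, −78 °C) and Andersen substitution on (1S,2R,5S)-menthyl (R)-4-methylbenzenesulfinate give (S at sulfur, E) alkenyl sulfoxide F11. Dichloroketene annulation as in step 15 gives trans-lactone F12, because the E geometry and the opposite sulfur configuration converge on the same C4 configuration. Bu3SnH as in step 16 then gives 23.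

Further compounds
F1 | step 15 | (R)-4-benzyl-3-[4-(tert-butoxy)-4-oxobutanoyl]-1,3-oxazolidin-2-one | CC(C)(C)OC(=O)CCC(=O)N1[C@H](Cc2ccccc2)COC1=O
F2 | step 15 | (4R)-4-benzyl-3-[(2R)-2-(Bf-methyl)-4-(tert-butoxy)-4-oxobutanoyl]-1,3-oxazolidin-2-one | O=C1OC[C@@H](Cc2ccccc2)N1C(=O)[C@@H](CC(=O)OC(C)(C)C)Cc1cc(OC)c2c(c1)[C@H](CO[Si](C)(C)C(C)(C)C)[C@@H](c1ccc(O[Si](C)(C)C(C)(C)C)c(OC)c1)O2
F3 | step 15 | tert-butyl (3R)-3-(Bf-methyl)-4-hydroxybutanoate | OC[C@@H](CC(=O)OC(C)(C)C)Cc1cc(OC)c2c(c1)[C@H](CO[Si](C)(C)C(C)(C)C)[C@@H](c1ccc(O[Si](C)(C)C(C)(C)C)c(OC)c1)O2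
F4 | step 17 | (4R)-4-benzyl-3-[(ArE)acetyl]-1,3-oxazolidin-2-one | COC(=O)c1cc(CC(=O)N2[C@H](Cc3ccccc3)COC2=O)c(O[Si](C)(C)C(C)(C)C)c(OC)c1
F5 | step 17 | (4R)-4-benzyl-3-[(2R,3R)-2-ArE-3-ArG-3-hydroxypropanoyl]-1,3-oxazolidin-2-one | COc1cc([C@H](O)[C@H](C(=O)N2[C@H](Cc3ccccc3)COC2=O)c2cc(C(=O)OC)cc(OC)c2O[Si](C)(C)C(C)(C)C)ccc1O[Si](C)(C)C(C)(C)C
F6 | step 17 | (1R,2S)-1-ArG-2-ArE-propane-1,3-diol | COc1cc([C@H](O)[C@H](CO)c2cc(C(=O)OC)cc(OC)c2O[Si](C)(C)C(C)(C)C)ccc1O[Si](C)(C)C(C)(C)C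
F7 | step 17 | (1R,2S)-1-ArG-2-ArE-3-(TBS-oxy)propan-1-ol | COc1cc([C@H](O)[C@H](CO[Si](C)(C)C(C)(C)C)c2cc(C(=O)OC)cc(OC)c2O[Si](C)(C)C(C)(C)C)ccc1O[Si](C)(C)C(C)(C)C
F8 | step 17 | (2S)-1-ArG-2-ArE-3-(TBS-oxy)propan-1-one | COc1cc(C(=O)[C@H](CO[Si](C)(C)C(C)(C)C)c2cc(C(=O)OC)cc(OC)c2O[Si](C)(C)C(C)(C)C)ccc1O[Si](C)(C)C(C)(C)C
F9 | step 17 | (1S,2S)-1-ArG-2-ArE-3-(TBS-oxy)propan-1-ol | COc1cc([C@@H](O)[C@H](CO[Si](C)(C)C(C)(C)C)c2cc(C(=O)OC)cc(OC)c2O[Si](C)(C)C(C)(C)C)ccc1O[Si](C)(C)C(C)(C)C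
F10 | step 13 | (2S,3R)-2-ArG-3-(TBS-oxymethyl)-5-[(2E)-3-iodoprop-2-en-1-yl]-7-methoxy-2,3-dihydro-1-benzofuran | I/C=C/Cc1cc(OC)c2c(c1)[C@H](CO[Si](C)(C)C(C)(C)C)[C@@H](c1ccc(O[Si](C)(C)C(C)(C)C)c(OC)c1)O2
F11 | step 13 | (S at sulfur, E) Bf–CH2–CH=CH–S(O)Tol | Cc1ccc(cc1)[S@@](=O)/C=C/Cc1cc(OC)c2c(c1)[C@H](CO[Si](C)(C)C(C)(C)C)[C@@H](c1ccc(O[Si](C)(C)C(C)(C)C)c(OC)c1)O2
F12 | step 13 | (4S,5S)-3,3-dichloro-4-(Bf-methyl)-5-(Tol-sulfanyl)oxolan-2-one | ClC1(Cl)C(=O)O[C@@H](Sc2ccc(C)cc2)[C@@H]1Cc1cc(OC)c2c(c1)[C@H](CO[Si](C)(C)C(C)(C)C)[C@@H](c1ccc(O[Si](C)(C)C(C)(C)C)c(OC)c1)O2
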